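In the larch run Z levelled off far above zero although Z and Q were charged one to one, and the cedar run did the same. Z and G together came to 99.8% and 98.5% at 50.0 min, so the Z left over was Z that no Q had reached.

| flask | Z | Q | X | remark | time |
|---|---|---|---|---|---|
| larch | 0.17 M | 1 equiv | 1 equiv (fed, over 2.0 min) | run made earlier |  |
| cedar | 0.38 M | 1 equiv | 1 equiv (fed, over 2.0 min) | run made earlier |  |
| flask | 0.25 M | 1.00 equiv | 1.00 equiv (fed, over 2.0 min) |  | 50 min |

| run | time / min | Z / % | G / % |
|---|---|---|---|
| larch | 4.00 | 36.2 | 63.4 |
| larch | 10.0 | 29.6 | 69.9 |
| larch | 20.0 | 28.0 | 71.8 |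
| larch | 50.0 | 27.6 | 72.2 |
| cedar | 4.00 | 25.5 | 74.0 |
| cedar | 10.0 | 24.2 | 74.5 |
| cedar | 20.0 | 24.1 | 77.0 |
| cedar | 50.0 | 22.8 | 75.7 |

(each reading ± 0.5 percentage points)

- the earlier runs were read with a standard deviation of 0.5 percentage points
- reactions considered so far: Z + Q -> G; Q + X -> D; 2 X -> J
- the reaction counts as stopped when no species that holds the Z changes by six tenths of a point or more over the second half of the time

1. the state of affairs at 50 min: stopped, and by what, or still going (Q has run out first / forward and back rates have come level / it is still moving / all of Z has reacted)
2. part of the Z gone at 50 min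
3. the G standing at 50 min, as a percentage of the Z charged

I reckoned the small thing rather than the large one. With Q at one equivalent, the Z left equals the part of the Q lost elsewhere. Averaging the last two Z readings gave 27.8% for larch and 23.4% for cedar, lower in the stronger run. One value therefore did not serve both concentrations. On a log scale of concentration the flask lay 0.479 of the way from larch to cedar.

That gave the flask's waste share w, the part of its charged Q lost to X rather than to Z, 25.7%. The rest of its Q, 74.3% of the Z charged, fell short of the whole Z. So I took Q as the limiting reagent, with G at that figure and Z at w.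

Time had to drop out for this to hold. From 20.0 min to 50.0 min larch Z fell 0.4 percentage points against a scatter of 0.5 points. Cedar Z fell 1.3 points, but cedar G fell 1.3 points as well, so I read both runs as level.

The forecast, from the same two runs, said Q has run out first, with 74.3% of Z gone and 74.2% G: “The more concentrated run wastes less Q because more X goes to J.”

    Z + Q → G (k = 0.0712 M⁻¹ s⁻¹)
    Q + X → D (k = 0.0815 M⁻¹ s⁻¹)
    2 X → J (k = 0.123 M⁻¹ s⁻¹)

The outcome for the flask was this: Q has run out first, with 0% of its Q charge left at 50.0 min, 73.9% of Z gone and 73.9% G. The largest change over its second half was 0.0073 points. Its waste share came to 26.1%, which is 0.37 points above my w. In the same flask with 2.50 equiv of Q, my w, taken over unchanged, left Q worth 186% of the Z charged after the loss to X, beyond the whole Z. That flask ended with Z at 0%, G at 100% and 31% of its Q left.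

(The runs are simulated on assumed constants, noise included.)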